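**Retrosynthetic overview**
1. Target 15 ⇐ pentabenzyl ether 14 by global hydrogenolysis; the single methyl ether comes in with a boronic acid.
2. Unit A (C3-linked flavanone, 2R,3S) ⇐ ligand-controlled dearomative 1,4-arylation of the 3-aryl γ-pyrone ring of 12 (C2 by catalyst, C3 trans by protonation).
3. Unit B (C8-linked flavanone, 2S) ⇐ the same dearomative arylation, antipodal ligand, on the unsubstituted γ-pyrone ring of the flat, achiral 3,8'-bichromone 10.
4. 10 ⇐ C3–C8' Negishi union of two copies of one chromone 6 (C3-zincated 6 + 8-iodide 8).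
5. 6 ⇐ 2,4,6-trihydroxyacetophenone 1. Ring order: both aromatic pyranone rings first, then the dihydropyranone of unit B, then that of unit A.

Assumption: the SMILES is read as (2R,3S), 2,3-trans, in the C3-linked flavanone (unit A) and (2S) in the C8-linked 4'-methoxyflavanone (unit B); both antipodes of t-BuPyOx [4-tert-butyl-2-(pyridin-2-yl)-4,5-dihydrooxazole] are taken as commercial.

**Route**

Step 1
Reactants: 1 2,4,6-trihydroxyacetophenone; 2 benzyl bromide
Product: 3 1-[2,4-bis(benzyloxy)-6-hydroxyphenyl]ethan-1-one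
Conditions: BnBr (2.1 equiv), K2CO3 (2.2 equiv), DMF, 0 °C to rt
Reagents that add atoms: benzyl bromide, BrCc1ccccc1
Why: Williamson etherification; after one ortho and the para phenol are benzylated, the last ortho phenol is locked in a hydrogen bond to the acetyl group and stays free, which is the handle for ring closure; no stereocentre.

Step 2
Reactants: 3 1-[2,4-bis(benzyloxy)-6-hydroxyphenyl]ethan-1-one; 4 N,N-dimethylformamide dimethyl acetal
Product: 6 5,7-bis(benzyloxy)-4H-chromen-4-one, via enaminone 5 (not isolated)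
Conditions: DMF-DMA (3 equiv), toluene, 100 °C; evaporate; conc. HCl, CH2Cl2, rt
Reagents that add atoms: N,N-dimethylformamide dimethyl acetal, COC(OC)N(C)C
Why: Enaminone condensation of the methyl ketone followed by acid-promoted addition–elimination of the free phenol with loss of dimethylamine (the classical enaminone chromone synthesis); aryl benzyl ethers survive brief HCl at rt; no stereocentre.

Step 3
Reactants: 6 5,7-bis(benzyloxy)-4H-chromen-4-one; 7 N-iodosuccinimide
Product: 8 5,7-bis(benzyloxy)-8-iodo-4H-chromen-4-one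
Conditions: NIS (1.05 equiv), CF3CO2H (0.2 equiv), MeCN/CH2Cl2, 0 °C to rt, dark
Reagents that add atoms: N-iodosuccinimide, O=C1CCC(=O)N1I
Why: Electrophilic aromatic iodination (SEAr); with the 5-oxygen alkylated, C8 (between the ring oxygen and one benzyloxy group) is the accessible activated carbon, whereas C6 lies between two benzyloxy groups, which is the trend known for 5,7-dialkoxyflavonoids; no stereocentre.

Step 4
Reactants: 6 5,7-bis(benzyloxy)-4H-chromen-4-one; 8 5,7-bis(benzyloxy)-8-iodo-4H-chromen-4-one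
Product: 10 5,5',7,7'-tetrakis(benzyloxy)-4H,4'H-[3,8'-bichromene]-4,4'-dione, via diarylzinc 9 (not isolated)
Conditions: 6 (1.25 equiv), Zn(TMP)2·2MgCl2·2LiCl (0.65 equiv; TMP = 2,2,6,6-tetramethylpiperidide), THF, −30 °C; then 8 (1.0 equiv), Pd(OAc)2 (4 mol %), SPhos (8 mol %), THF, 50 °C
Reagents that add atoms: none
Why: Carbonyl-directed C3 zincation of the chromone (MgCl2 on the carbonyl steers the amide base to the neighbouring C–H; an iodine quench of an aliquot confirms the site) followed by Negishi cross-coupling, with SPhos handling the di-ortho-substituted iodide; no stereocentre, and the new aryl–aryl axis rotates on the laboratory time scale.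

Step 5
Reactants: 10 5,5',7,7'-tetrakis(benzyloxy)-4H,4'H-[3,8'-bichromene]-4,4'-dione; 11 4-methoxyphenylboronic acid
Product: 12 5,7-bis(benzyloxy)-3-[(2S)-5,7-bis(benzyloxy)-2-(4-methoxyphenyl)-4-oxo-3,4-dihydro-2H-chromen-8-yl]-4H-chromen-4-one
Conditions: 11 (1.5 equiv), Pd(OCOCF3)2 (7.5 mol %), (R)-t-BuPyOx (9 mol %), NH4PF6 (30 mol %), H2O (5 equiv), ClCH2CH2Cl, 60 °C
Reagents that add atoms: 4-methoxyphenylboronic acid, COc1ccc(B(O)O)cc1
Why: Dearomative asymmetric conjugate arylation (cationic divalent palladium/pyridine–oxazoline with an arylboronic acid): only the 2,3-unsubstituted γ-pyrone ring undergoes carbopalladation, the ligand selects the face to give (2S) (sense taken from the cyclic-enone model, checked by CD), and the base-free medium prevents retro-oxa-Michael racemisation.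

Step 6
Reactants: 12 5,7-bis(benzyloxy)-3-[(2S)-5,7-bis(benzyloxy)-2-(4-methoxyphenyl)-4-oxo-3,4-dihydro-2H-chromen-8-yl]-4H-chromen-4-one; 13 4-(benzyloxy)phenylboronic acid
Product: 14 (2R,3S)-5,7-bis(benzyloxy)-2-[4-(benzyloxy)phenyl]-3-[(2S)-5,7-bis(benzyloxy)-2-(4-methoxyphenyl)-4-oxo-3,4-dihydro-2H-chromen-8-yl]-2,3-dihydro-4H-chromen-4-one
Conditions: 13 (3 equiv, in portions), Pd(OCOCF3)2 (15 mol %), (S)-t-BuPyOx (18 mol %), NH4PF6 (45 mol %), H2O (5 equiv), ClCH2CH2Cl, 80 °C; then camphorsulfonic acid (10 mol %), CHCl3, rt if any 2,3-cis isomer is present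
Reagents that add atoms: 4-(benzyloxy)phenylboronic acid, OB(O)c1ccc(OCc2ccccc2)cc1
Why: Proposed new method: dearomative conjugate arylation of a 3-aryl chromone, in which the cationic aryl–palladium adds syn across C2=C3 of the remaining γ-pyrone ring on the face next to the unsubstituted ring-oxygen edge of the orthogonal 3-aryl group, the antipodal ligand sets C2 as (R), the benzylic C3 palladium enolate is protonated and the acidic C3–H equilibrates to the diequatorial trans (3S) isomer, and any wrong-face product is a separable diastereomer because unit B is already (S); the closest known reactions are the same palladium/pyridine–oxazoline arylation of chromones and of β,β-disubstituted enones, and copper-mediated conjugate additions to isoflavones that give trans-2,3-disubstituted chromanones.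

Step 7
Reactants: 14 (2R,3S)-5,7-bis(benzyloxy)-2-[4-(benzyloxy)phenyl]-3-[(2S)-5,7-bis(benzyloxy)-2-(4-methoxyphenyl)-4-oxo-3,4-dihydro-2H-chromen-8-yl]-2,3-dihydro-4H-chromen-4-one
Product: 15 (2R,3S)-5,7-dihydroxy-2-(4-hydroxyphenyl)-3-[(2S)-5,7-dihydroxy-2-(4-methoxyphenyl)-4-oxo-3,4-dihydro-2H-chromen-8-yl]-2,3-dihydro-4H-chromen-4-one (CNP0140544.1)
Conditions: H2 (1 atm), 10% Pd/C, EtOAc/MeOH, rt, stop at full conversion
Reagents that add atoms: none
Why: Catalytic hydrogenolysis of the five aryl benzyl ethers under neutral conditions, which is much faster than cleavage of the flavanone C2–O bonds and leaves the methyl ether, both ketones and all three stereocentres untouched.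

**Compound list**
1 | 2,4,6-trihydroxyacetophenone | CC(=O)c1c(O)cc(O)cc1O | starting material
2 | benzyl bromide | BrCc1ccccc1 | starting material
3 | 1-[2,4-bis(benzyloxy)-6-hydroxyphenyl]ethan-1-one | CC(=O)c1c(O)cc(OCc2ccccc2)cc1OCc1ccccc1 | intermediate
4 | N,N-dimethylformamide dimethyl acetal | COC(OC)N(C)C | starting material
5 | (E)-1-[2,4-bis(benzyloxy)-6-hydroxyphenyl]-3-(dimethylamino)prop-2-en-1-one | CN(C)/C=C/C(=O)c1c(O)cc(OCc2ccccc2)cc1OCc1ccccc1 | intermediate
6 | 5,7-bis(benzyloxy)-4H-chromen-4-one | O=c1ccoc2cc(OCc3ccccc3)cc(OCc3ccccc3)c12 | intermediate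
7 | N-iodosuccinimide | O=C1CCC(=O)N1I | starting material
8 | 5,7-bis(benzyloxy)-8-iodo-4H-chromen-4-one | O=c1ccoc2c(I)c(OCc3ccccc3)cc(OCc3ccccc3)c12 | intermediate
9 | bis[5,7-bis(benzyloxy)-4-oxo-4H-chromen-3-yl]zinc (as its MgCl2/LiCl complex) | O=c1c([Zn]c2coc3cc(OCc4ccccc4)cc(OCc4ccccc4)c3c2=O)coc2cc(OCc3ccccc3)cc(OCc3ccccc3)c12 | intermediate
10 | 5,5',7,7'-tetrakis(benzyloxy)-4H,4'H-[3,8'-bichromene]-4,4'-dione | O=c1c(-c2c(OCc3ccccc3)cc(OCc3ccccc3)c3c(=O)ccoc23)coc2cc(OCc3ccccc3)cc(OCc3ccccc3)c12 | intermediate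
11 | 4-methoxyphenylboronic acid | COc1ccc(B(O)O)cc1 | starting material
12 | 5,7-bis(benzyloxy)-3-[(2S)-5,7-bis(benzyloxy)-2-(4-methoxyphenyl)-4-oxo-3,4-dihydro-2H-chromen-8-yl]-4H-chromen-4-one | COc1ccc([C@@H]2CC(=O)c3c(OCc4ccccc4)cc(OCc4ccccc4)c(-c4coc5cc(OCc6ccccc6)cc(OCc6ccccc6)c5c4=O)c3O2)cc1 | intermediate
13 | 4-(benzyloxy)phenylboronic acid | OB(O)c1ccc(OCc2ccccc2)cc1 | starting material
14 | (2R,3S)-5,7-bis(benzyloxy)-2-[4-(benzyloxy)phenyl]-3-[(2S)-5,7-bis(benzyloxy)-2-(4-methoxyphenyl)-4-oxo-3,4-dihydro-2H-chromen-8-yl]-2,3-dihydro-4H-chromen-4-one | COc1ccc([C@@H]2CC(=O)c3c(OCc4ccccc4)cc(OCc4ccccc4)c([C@@H]4C(=O)c5c(OCc6ccccc6)cc(OCc6ccccc6)cc5O[C@H]4c4ccc(OCc5ccccc5)cc4)c3O2)cc1 | intermediate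
15 | (2R,3S)-5,7-dihydroxy-2-(4-hydroxyphenyl)-3-[(2S)-5,7-dihydroxy-2-(4-methoxyphenyl)-4-oxo-3,4-dihydro-2H-chromen-8-yl]-2,3-dihydro-4H-chromen-4-one | COc1ccc([C@@H]2CC(=O)c3c(O)cc(O)c([C@@H]4C(=O)c5c(O)cc(O)cc5O[C@H]4c4ccc(O)cc4)c3O2)cc1 | target

**Totals**
Total step count: 7. Longest linear sequence: 7 (1 → 3 → 6 → 8 → 10 → 12 → 14 → 15).

**Steps most likely to fail, with fallbacks**

Step 6 (arylation of the hindered 3-aryl pyrone; both reactivity and facial sense are unproven). The fallback sets out from 12 and comes back at 14. Compound 12 is O-silylated with t-BuMe2SiOSO2CF3 (CH2Cl2, −40 °C) to the fully aromatic 4-silyloxybenzopyrylium triflate F1. Commercial potassium [4-(benzyloxy)phenyl]trifluoroborate then transfers its aryl group from boron to C2 of this cation (Petasis-type ipso transfer, so no metal has to bind the crowded C3). This gives the silyl enol ether F2 and its C2 epimer F3 in an uncontrolled ratio. Hydrolysis with 1 M HCl/THF sets the C3 aryl trans to the C2 aryl and gives 14 together with its (2S,3R,2''S) diastereomer F4. Because unit B is already (S), 14 and F4 are diastereomers and are separated on silica, so the route rejoins at 14 with about half the material.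

Step 4 (site of C–H zincation and stability of the 3-metallated chromone). The fallback sets out from 3 and comes back at 10. Compound 3 is taken to enaminone 5 as in step 2, but the crude enaminone is cyclised with iodine (I2, CHCl3, rt; iodocyclisation with loss of dimethylamine) to 5,7-bis(benzyloxy)-3-iodo-4H-chromen-4-one F5. Zinc insertion (Zn dust, LiCl, THF, 25 °C) gives the regiochemically unambiguous [5,7-bis(benzyloxy)-4-oxo-4H-chromen-3-yl]zinc iodide F6. F6 is coupled with 8 under the Pd(OAc)2/SPhos conditions of step 4 to return at 10.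

Step 3 (C8 versus C6 iodination of 6). The fallback sets out from 3 and comes back at 8. Compound 3 is iodinated before ring formation (NIS, CH2Cl2/MeOH, 0 °C) at the less hindered carbon next to its free, chelated phenol, giving 1-[4,6-bis(benzyloxy)-2-hydroxy-3-iodophenyl]ethan-1-one F7. DMF-DMA converts F7 to the enaminone (E)-1-[4,6-bis(benzyloxy)-2-hydroxy-3-iodophenyl]-3-(dimethylamino)prop-2-en-1-one F8. HCl/CH2Cl2 then closes the pyranone ring through the only free phenol, which places iodine at C8 by construction and returns at 8.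

**Further compounds**
F1 | step 6 | 5,7-bis(benzyloxy)-3-[(2S)-5,7-bis(benzyloxy)-2-(4-methoxyphenyl)-4-oxo-3,4-dihydro-2H-chromen-8-yl]-4-[(tert-butyldimethylsilyl)oxy]chromenylium trifluoromethanesulfonate | COc1ccc([C@@H]2CC(=O)c3c(OCc4ccccc4)cc(OCc4ccccc4)c(-c4c[o+]c5cc(OCc6ccccc6)cc(OCc6ccccc6)c5c4O[Si](C)(C)C(C)(C)C)c3O2)cc1.[O-]S(=O)(=O)C(F)(F)F
F2 | step 6 | (2S)-5,7-bis(benzyloxy)-8-{(2S)-5,7-bis(benzyloxy)-2-[4-(benzyloxy)phenyl]-4-[(tert-butyldimethylsilyl)oxy]-2H-chromen-3-yl}-2-(4-methoxyphenyl)-2,3-dihydro-4H-chromen-4-one (chromene C2 is S by CIP here and becomes 2R in 14) | COc1ccc([C@@H]2CC(=O)c3c(OCc4ccccc4)cc(OCc4ccccc4)c(C4=C(O[Si](C)(C)C(C)(C)C)c5c(OCc6ccccc6)cc(OCc6ccccc6)cc5O[C@H]4c4ccc(OCc5ccccc5)cc4)c3O2)cc1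
F3 | step 6 | (2S)-5,7-bis(benzyloxy)-8-{(2R)-5,7-bis(benzyloxy)-2-[4-(benzyloxy)phenyl]-4-[(tert-butyldimethylsilyl)oxy]-2H-chromen-3-yl}-2-(4-methoxyphenyl)-2,3-dihydro-4H-chromen-4-one (C2 epimer of F2) | COc1ccc([C@@H]2CC(=O)c3c(OCc4ccccc4)cc(OCc4ccccc4)c(C4=C(O[Si](C)(C)C(C)(C)C)c5c(OCc6ccccc6)cc(OCc6ccccc6)cc5O[C@@H]4c4ccc(OCc5ccccc5)cc4)c3O2)cc1
F4 | step 6 | (2S,3R)-5,7-bis(benzyloxy)-2-[4-(benzyloxy)phenyl]-3-[(2S)-5,7-bis(benzyloxy)-2-(4-methoxyphenyl)-4-oxo-3,4-dihydro-2H-chromen-8-yl]-2,3-dihydro-4H-chromen-4-one | COc1ccc([C@@H]2CC(=O)c3c(OCc4ccccc4)cc(OCc4ccccc4)c([C@H]4C(=O)c5c(OCc6ccccc6)cc(OCc6ccccc6)cc5O[C@@H]4c4ccc(OCc5ccccc5)cc4)c3O2)cc1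
F5 | step 4 | 5,7-bis(benzyloxy)-3-iodo-4H-chromen-4-one | O=c1c(I)coc2cc(OCc3ccccc3)cc(OCc3ccccc3)c12
F6 | step 4 | [5,7-bis(benzyloxy)-4-oxo-4H-chromen-3-yl]zinc iodide | O=c1c([Zn]I)coc2cc(OCc3ccccc3)cc(OCc3ccccc3)c12
F7 | step 3 | 1-[4,6-bis(benzyloxy)-2-hydroxy-3-iodophenyl]ethan-1-one | CC(=O)c1c(O)c(I)c(OCc2ccccc2)cc1OCc1ccccc1
F8 | step 3 | (E)-1-[4,6-bis(benzyloxy)-2-hydroxy-3-iodophenyl]-3-(dimethylamino)prop-2-en-1-one | CN(C)/C=C/C(=O)c1c(O)c(I)c(OCc2ccccc2)cc1OCc1ccccc1
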